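**Retrosynthetic overview**
- Last operations: removal of a MOM ether (ring-A OH) and a copper-catalysed C–O coupling (ring-C OCH3) on a bromo pentacycle.
- Ring B (closed last): intramolecular palladium-catalysed α-alkenylation of an aryl methyl ketone onto the C–Br next to the dienone carbonyl.
- Key C–C bond (ring A to ring C): Suzuki–Miyaura coupling of an ortho-acetyl aryl boronate (fragment 1, from resorcinol by ketone-directed Ir C–H borylation) with the β-bromoenone of a tribromo tricycle (fragment 2).
- Fragment 2 (rings C, D, E): a new enantioselective desymmetrising annulation of the achiral tetrabromo p-quinol (from p-cresol) with 1-pyrroline (from pyrrolidine) forms rings D and E together and sets both stereocentres.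
- Ring order: A and C come from the two arenes, D and E are formed in one step, B is formed last.

Assumption: the ring-B keto form drawn in the SMILES (C9=O with C10H2) is the isolated form of the target. The sense of induction of the step 8 catalyst has to be fixed by experiment.

**Route**

Step 1
Reactants: 1 resorcinol; 2 acetic acid
Product: 3 1-(2,4-dihydroxyphenyl)ethan-1-one
Conditions: ZnCl2 (1.2 equiv), AcOH, 140 °C
Reagents that add atoms: none
Why: Nencki reaction (ZnCl2-promoted Friedel–Crafts acylation by the free acid) acylates resorcinol at C4, ortho to one OH and para to the other.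

Step 2
Reactants: 3 1-(2,4-dihydroxyphenyl)ethan-1-one
Product: 4 1-(2-hydroxy-4-methoxyphenyl)ethan-1-one
Conditions: MeI (1.05 equiv), K2CO3 (1.1 equiv), acetone, 56 °C
Reagents that add atoms: iodomethane, CI
Why: Williamson ether synthesis is selective for the 4-OH because the 2-OH is hydrogen-bonded to the ketone and far less nucleophilic.

Step 3
Reactants: 4 1-(2-hydroxy-4-methoxyphenyl)ethan-1-one
Product: 5 1-[4-methoxy-2-(methoxymethoxy)phenyl]ethan-1-one
Conditions: MOMCl (1.5 equiv), K2CO3 (2 equiv), acetone, 56 °C
Reagents that add atoms: chloromethyl methyl ether, COCCl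
Why: Williamson-type O-alkylation protects the chelated phenol as an acetal that survives base, boron and palladium chemistry and is later removed with mild acid.

Step 4
Reactants: 5 1-[4-methoxy-2-(methoxymethoxy)phenyl]ethan-1-one
Product: 6 1-[4-methoxy-2-(methoxymethoxy)-6-(4,4,5,5-tetramethyl-1,3,2-dioxaborolan-2-yl)phenyl]ethan-1-one (fragment 1)
Conditions: B2pin2 (1.2 equiv), [Ir(OMe)(cod)]2 (2.5 mol%), AsPh3 (10 mol%), octane, 120 °C
Reagents that add atoms: bis(pinacolato)diboron, CC1(C)OB(OC1(C)C)B1OC(C)(C)C(C)(C)O1
Why: Ketone-directed iridium-catalysed ortho C–H borylation: with the monodentate AsPh3 ligand the carbonyl oxygen binds iridium and delivers boron to the only C–H ortho to the acetyl group.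

Step 5
Reactants: 7 pyrrolidine
Product: 8 1-pyrroline (3,4-dihydro-2H-pyrrole)
Conditions: Na2S2O8 (1.0 equiv), AgNO3 (0.5 mol%), NaOH (2 equiv), H2O, 0 °C; extracted and used at once as a toluene solution (monomer in equilibrium with its trimer)
Reagents that add atoms: none
Why: Silver-catalysed persulfate dehydrogenation of a secondary amine gives the cyclic imine, which is made fresh because it trimerises on storage.

Step 6
Reactants: 9 p-cresol
Product: 10 2,3,5,6-tetrabromo-4-methylphenol
Conditions: Br2 (6 equiv), AlBr3 (5 mol%), 1,2-dichloroethane, 0 to 60 °C, dark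
Reagents that add atoms: bromine, BrBr
Why: Exhaustive electrophilic aromatic bromination: OH activates C2 and C6, the Lewis acid forces substitution at C3 and C5, and the dark, non-radical conditions leave the methyl group alone.

Step 7
Reactants: 10 2,3,5,6-tetrabromo-4-methylphenol
Product: 11 2,3,5,6-tetrabromo-4-hydroxy-4-methylcyclohexa-2,5-dien-1-one
Conditions: PhI(OCOCF3)2 (1.2 equiv), MeCN/H2O (3:1), 0 °C to rt
Reagents that add atoms: water, O
Why: Oxidative dearomatisation of a para-alkylphenol by a trivalent iodine reagent, with water attacking the para carbon, gives the p-quinol, which is achiral because its two bromoenone arms are mirror images.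

Step 8
Reactants: 11 2,3,5,6-tetrabromo-4-hydroxy-4-methylcyclohexa-2,5-dien-1-one; 8 1-pyrroline
Product: 13 (3aS,4aS)-5,6,8-tribromo-4a-methyl-1,2,3,3a-tetrahydrobenzo[d]pyrrolo[2,1-b][1,3]oxazol-7(4aH)-one (fragment 2), via hemiaminal ether 12 (not isolated)
Conditions: 8 (1.3 equiv, added over 6 h), 3,3'-bis(2,4,6-triisopropylphenyl)-1,1'-binaphthyl-2,2'-diyl hydrogen phosphate (10 mol%, whichever enantiomer leads to the 3aS,4aS product), Na2CO3 (1.5 equiv), 4 Å MS, toluene, −20 °C
Reagents that add atoms: none
Why: Proposed new method: a chiral phosphoric acid catalysed desymmetrising (3+2) annulation of a prochiral 3,5-dibromo-p-quinol with a cyclic imine, in which the phosphate ion-pairs with protonated 8 and hydrogen-bonds the quinol OH, the O–H adds to C=N to give hemiaminal ether 12, and its N–H closes 5-exo onto one of the two diastereotopic β-bromoenone carbons (aza-Michael addition, then loss of bromide, taken up by Na2CO3); hemiaminal formation is reversible and the ring fusion is expected to strongly prefer the aminal H syn to the methyl group, so the catalyst-chosen (S) aminal carbon decides which arm is attacked and thereby fixes the quaternary carbon (4aS here, the R centre of the target), while slow addition keeps free imine low to suppress an uncatalysed N-first attack; the closest known reaction type is the chiral phosphoric acid catalysed acetalisation/oxa-Michael desymmetrisation of p-quinols with aldehydes (and aza-Michael desymmetrisations of cyclohexadienones), not yet shown with imines, with a β-halide leaving group or on perhalogenated quinols.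

Step 9
Reactants: 13 fragment 2; 6 fragment 1
Product: 14 (3aS,4aR)-5-[2-acetyl-5-methoxy-3-(methoxymethoxy)phenyl]-6,8-dibromo-4a-methyl-1,2,3,3a-tetrahydrobenzo[d]pyrrolo[2,1-b][1,3]oxazol-7(4aH)-one
Conditions: Pd(OAc)2 (5 mol%), SPhos (10 mol%), K3PO4 (3 equiv), toluene/H2O (10:1), 70 °C
Reagents that add atoms: none
Why: Suzuki–Miyaura coupling: zerovalent palladium inserts fastest into the C5–Br bond, the β-position of the bromoenone (a vinylogous acyl bromide), leaving the α C–Br bonds at C6 and C8, SPhos copes with the hindered partners, and no stereocentre is touched.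

Step 10
Reactants: 14 the Suzuki product
Product: 15 (4R)-2-bromo-6-methoxy-8-(methoxymethoxy)-4-methyl-4,10-dihydrophenanthrene-1,9-dione bridged from C3 (N) to the C4 oxygen by (2S)-pyrrolidine-1,2-diyl
Conditions: Pd2(dba)3 (2.5 mol%), XPhos (6 mol%), K3PO4 (2.5 equiv), toluene, 90 °C, argon
Reagents that add atoms: none
Why: Intramolecular palladium-catalysed α-alkenylation of a ketone enolate (Buchwald–Hartwig-type enolate coupling): oxidative addition into the electron-poor C6–Br bond held next to the acetyl group and reductive elimination with the potassium enolate close the six-membered ring B, while the electron-rich C–Br of the vinylogous amide reacts more slowly.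

Step 11
Reactants: 15 the bromo pentacycle
Product: 16 (4R)-2,6-dimethoxy-8-(methoxymethoxy)-4-methyl-4,10-dihydrophenanthrene-1,9-dione bridged from C3 (N) to the C4 oxygen by (2S)-pyrrolidine-1,2-diyl
Conditions: CuBr (20 mol%), 3,4,7,8-tetramethyl-1,10-phenanthroline (40 mol%), Cs2CO3 (2 equiv), MeOH/toluene (1:2), 90 °C, argon
Reagents that add atoms: methanol, CO
Why: Ullmann-type copper-catalysed C–O coupling of the vinyl bromide with methanol, helped by chelation of copper to the neighbouring carbonyl, installs the ring-C methoxy group without touching the N,O-acetal or the MOM ether.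

Step 12
Reactants: 16 the MOM-protected target
Product: 17 (4R)-8-hydroxy-2,6-dimethoxy-4-methyl-4,10-dihydrophenanthrene-1,9-dione bridged from C3 (N) to the C4 oxygen by (2S)-pyrrolidine-1,2-diyl (target CNP0528850.1)
Conditions: TFA/CH2Cl2 (1:10), 0 °C; aq. NaHCO3 work-up
Reagents that add atoms: none
Why: Acid cleavage of the MOM acetal is fast for a phenol ether chelated to the peri ketone, the quaternary carbon cannot epimerise, and the brief acid exposure lets the aminal carbon settle in what is expected to be its preferred configuration (H syn to CH3).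

**Compound list**
1 | resorcinol | Oc1cccc(O)c1 | starting material
2 | acetic acid | CC(=O)O | starting material
3 | 1-(2,4-dihydroxyphenyl)ethan-1-one | CC(=O)c1ccc(O)cc1O | intermediate
4 | 1-(2-hydroxy-4-methoxyphenyl)ethan-1-one | CC(=O)c1ccc(OC)cc1O | intermediate
5 | 1-[4-methoxy-2-(methoxymethoxy)phenyl]ethan-1-one | CC(=O)c1ccc(OC)cc1OCOC | intermediate
6 | 1-[4-methoxy-2-(methoxymethoxy)-6-(4,4,5,5-tetramethyl-1,3,2-dioxaborolan-2-yl)phenyl]ethan-1-one (fragment 1) | CC(=O)c1c(OCOC)cc(OC)cc1B1OC(C)(C)C(C)(C)O1 | intermediate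
7 | pyrrolidine | C1CCNC1 | starting material
8 | 1-pyrroline (3,4-dihydro-2H-pyrrole) | C1CC=NC1 | intermediate
9 | p-cresol | Cc1ccc(O)cc1 | starting material
10 | 2,3,5,6-tetrabromo-4-methylphenol | Cc1c(Br)c(Br)c(O)c(Br)c1Br | intermediate
11 | 2,3,5,6-tetrabromo-4-hydroxy-4-methylcyclohexa-2,5-dien-1-one | CC1(O)C(Br)=C(Br)C(=O)C(Br)=C1Br | intermediate
12 | 2,3,5,6-tetrabromo-4-methyl-4-{[(2S)-pyrrolidin-2-yl]oxy}cyclohexa-2,5-dien-1-one (hemiaminal ether, not isolated) | CC1(O[C@H]2CCCN2)C(Br)=C(Br)C(=O)C(Br)=C1Br | intermediate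
13 | (3aS,4aS)-5,6,8-tribromo-4a-methyl-1,2,3,3a-tetrahydrobenzo[d]pyrrolo[2,1-b][1,3]oxazol-7(4aH)-one (fragment 2) | BrC1=C2N3CCC[C@@H]3O[C@]2(C)C(Br)=C(Br)C1=O | intermediate
14 | (3aS,4aR)-5-[2-acetyl-5-methoxy-3-(methoxymethoxy)phenyl]-6,8-dibromo-4a-methyl-1,2,3,3a-tetrahydrobenzo[d]pyrrolo[2,1-b][1,3]oxazol-7(4aH)-one | BrC1=C2N3CCC[C@@H]3O[C@]2(C)C(c2cc(OC)cc(OCOC)c2C(C)=O)=C(Br)C1=O | intermediate
15 | (4R)-2-bromo-6-methoxy-8-(methoxymethoxy)-4-methyl-4,10-dihydrophenanthrene-1,9-dione bridged from C3 (N) to the C4 oxygen by (2S)-pyrrolidine-1,2-diyl | BrC1=C2N3CCC[C@@H]3O[C@]2(C)C2=C(CC(=O)c3c(OCOC)cc(OC)cc32)C1=O | intermediate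
16 | (4R)-2,6-dimethoxy-8-(methoxymethoxy)-4-methyl-4,10-dihydrophenanthrene-1,9-dione bridged from C3 (N) to the C4 oxygen by (2S)-pyrrolidine-1,2-diyl | COC1=C2N3CCC[C@@H]3O[C@]2(C)C2=C(CC(=O)c3c(OCOC)cc(OC)cc32)C1=O | intermediate
17 | (4R)-8-hydroxy-2,6-dimethoxy-4-methyl-4,10-dihydrophenanthrene-1,9-dione bridged from C3 (N) to the C4 oxygen by (2S)-pyrrolidine-1,2-diyl (CNP0528850.1) | COC1=C2N3CCC[C@@H]3O[C@]2(C)C2=C(CC(=O)c3c(O)cc(OC)cc32)C1=O | target

**Step count and risks**

Total step count: 12. Longest linear sequence: 8 (steps 1 to 4, then 9 to 12).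

The three steps most likely to fail:

Step 8 (the proposed new annulation). The neutral imine may attack a β-bromoenone carbon without the catalyst, which would erode the ee, and the diastereomer ratio at the aminal carbon is untested. Fallback with known chemistry, setting out from 11 and coming back at 13: 11 is treated with L-proline (NaHCO3, MeCN/H2O, 0 °C to rt), whose secondary amine displaces one β-bromide by addition–elimination. This gives N-[(6S)-2,4,5-tribromo-6-hydroxy-6-methyl-3-oxocyclohexa-1,4-dien-1-yl]-L-proline F1 together with its diastereomer N-[(6R)-2,4,5-tribromo-6-hydroxy-6-methyl-3-oxocyclohexa-1,4-dien-1-yl]-L-proline F2. The two are separated by chromatography or crystallisation. F1 then undergoes oxidative radical decarboxylation (PhI(OAc)2, I2, CH2Cl2, visible light, rt), and the resulting cyclic iminium ion is trapped by the tertiary alcohol to give 13.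

Step 10 (ring-B closure). The base-mediated enolate coupling may suffer from reaction at the second C–Br bond or from enolate addition to the dienone. Fallback setting out from 14 and coming back at 15: the methyl ketone is converted into the silyl enol ether (3aS,4aR)-6,8-dibromo-5-{5-methoxy-3-(methoxymethoxy)-2-[1-(trimethylsilyloxy)ethenyl]phenyl}-4a-methyl-1,2,3,3a-tetrahydrobenzo[d]pyrrolo[2,1-b][1,3]oxazol-7(4aH)-one F3 (TMSOTf, Et3N, CH2Cl2, 0 °C). F3 is cyclised without added base through its tin enolate (Bu3SnF, PdCl2[P(o-tol)3]2 3 mol%, toluene, 100 °C) to give 15.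

Step 11 (C–O coupling). The α-bromo vinylogous amide may stall or lose bromine by reduction. Fallback setting out from 15 and coming back at 16: Miyaura borylation (B2pin2, PdCl2(dppf) 5 mol%, KOAc, dioxane, 80 °C) gives the 2-(4,4,5,5-tetramethyl-1,3,2-dioxaborolan-2-yl) analogue of 15 F4. Oxidation (NaBO3·4H2O, THF/H2O, rt) gives the 2-hydroxy analogue of 15 F5. O-methylation of this acidic enol with TMSCHN2 (MeOH/toluene, 0 °C) gives 16.

Further compounds
F1 | step 8 | N-[(6S)-2,4,5-tribromo-6-hydroxy-6-methyl-3-oxocyclohexa-1,4-dien-1-yl]-L-proline | BrC1=C(N2CCC[C@H]2C(=O)O)[C@@](O)(C)C(Br)=C(Br)C1=O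
F2 | step 8 | N-[(6R)-2,4,5-tribromo-6-hydroxy-6-methyl-3-oxocyclohexa-1,4-dien-1-yl]-L-proline | BrC1=C(N2CCC[C@H]2C(=O)O)[C@](O)(C)C(Br)=C(Br)C1=O
F3 | step 10 | (3aS,4aR)-6,8-dibromo-5-{5-methoxy-3-(methoxymethoxy)-2-[1-(trimethylsilyloxy)ethenyl]phenyl}-4a-methyl-1,2,3,3a-tetrahydrobenzo[d]pyrrolo[2,1-b][1,3]oxazol-7(4aH)-one | BrC1=C2N3CCC[C@@H]3O[C@]2(C)C(c2cc(OC)cc(OCOC)c2C(=C)O[Si](C)(C)C)=C(Br)C1=O
F4 | step 11 | 2-(4,4,5,5-tetramethyl-1,3,2-dioxaborolan-2-yl) analogue of 15 (boron in place of bromine at C2) | CC1(C)OB(OC1(C)C)C1=C2N3CCC[C@@H]3O[C@]2(C)C2=C(CC(=O)c3c(OCOC)cc(OC)cc32)C1=O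
F5 | step 11 | 2-hydroxy analogue of 15 (OH in place of bromine at C2) | OC1=C2N3CCC[C@@H]3O[C@]2(C)C2=C(CC(=O)c3c(OCOC)cc(OC)cc32)C1=O
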